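**Assumption:** neolignan numbering is used (C7 = benzylic carbon, C8 = aryloxy-bearing carbon, C9 = methyl); the target is read from the SMILES as (7R,8S), the erythro isomer, and 4-allyl-2,6-dimethoxyphenol (methoxyeugenol) is taken as a purchasable compound.

## Retrosynthetic overview

1. Target 17 ⇐ O-acetylation of erythro alcohol 16 ⇐ Mitsunobu inversion at C7 of threo alcohol 14, because a syn aldol delivers the threo series.
2. 14 ⇐ deoxygenation of C9 (CH2OTs → CH3) of diol 12 ⇐ reductive removal of the auxiliary from aldol adduct 11.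
3. Key C7–C8 bond: Evans syn boron aldol between the N-(aryloxyacetyl)oxazolidinone 7 and 3,4-dimethoxybenzaldehyde 8, which sets C8 (S) and C7 (S) in one step.
4. 7 ⇐ methoxyeugenol 1 + ethyl bromoacetate 2 (Williamson ether), saponification, N-acylation of (R)-4-benzyl-2-oxazolidinone 5.
5. No ring is formed: both benzene rings are bought (in 1 and 8), and the oxazolidinone ring is a bought, recoverable auxiliary.

## Route

Step 1
Reactants: 1 4-allyl-2,6-dimethoxyphenol; 2 ethyl bromoacetate
Product: 3 ethyl 2-(4-allyl-2,6-dimethoxyphenoxy)acetate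
Conditions: K2CO3, acetone, reflux
Reagents that add atoms: none
Why: Williamson ether synthesis in which the phenoxide of 1 displaces bromide from the activated α-bromo ester by SN2, K2CO3 being too weak a base to isomerise the allyl group.

Step 2
Reactants: 3 ethyl 2-(4-allyl-2,6-dimethoxyphenoxy)acetate
Product: 4 2-(4-allyl-2,6-dimethoxyphenoxy)acetic acid
Conditions: LiOH, THF/H2O, rt; then 1 M HCl
Reagents that add atoms: lithium hydroxide [Li+].[OH-]
Why: Saponification of an unhindered ethyl ester at room temperature, which leaves the allyl group and the aryl ethers untouched.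

Step 3
Reactants: 4 2-(4-allyl-2,6-dimethoxyphenoxy)acetic acid; 5 (R)-4-benzyl-2-oxazolidinone
Product: 7 (R)-4-benzyl-3-[2-(4-allyl-2,6-dimethoxyphenoxy)acetyl]oxazolidin-2-one, via mixed pivalic anhydride 6 (not isolated)
Conditions: PivCl, Et3N, THF, −20 °C; then LiCl, 5, −20 °C → rt
Reagents that add atoms: none
Why: N-acylation of the oxazolidinone through a mixed anhydride (LiCl/Et3N activation), in which the nucleophile attacks the unhindered aryloxyacetyl carbonyl and not the pivaloyl carbonyl, and no stereocenter is touched.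

Step 4
Reactants: 7 (R)-4-benzyl-3-[2-(4-allyl-2,6-dimethoxyphenoxy)acetyl]oxazolidin-2-one; 8 3,4-dimethoxybenzaldehyde
Product: 11 (R)-4-benzyl-3-[(2R,3S)-2-(4-allyl-2,6-dimethoxyphenoxy)-3-(3,4-dimethoxyphenyl)-3-hydroxypropanoyl]oxazolidin-2-one, via Z-boron enolate 9 (not isolated), via boron aldolate 10 (not isolated)
Conditions: Bu2BOTf, iPr2NEt, CH2Cl2, −78 → 0 °C; 8, −78 → 0 °C; then pH 7 buffer, MeOH, 30% H2O2, 0 °C
Reagents that add atoms: none
Why: Evans syn aldol in which the Z-enolate 9 adds to 8 through a closed Zimmerman–Traxler chair on the enolate face opposite the benzyl group, setting both new centers (2R,3S in 11, which is 8S and 7S of the neolignan, the threo series).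

Step 5
Reactants: 11 the syn aldol adduct
Product: 12 (1S,2S)-2-(4-allyl-2,6-dimethoxyphenoxy)-1-(3,4-dimethoxyphenyl)propane-1,3-diol
Conditions: LiBH4, MeOH (2 equiv), THF, 0 °C
Reagents that add atoms: none
Why: Reductive cleavage of the exocyclic imide carbonyl by hydride gives the primary alcohol and releases auxiliary 5, without touching C7, C8 or the alkene.

Step 6
Reactants: 12 the threo 1,3-diol
Product: 13 (2S,3S)-2-(4-allyl-2,6-dimethoxyphenoxy)-3-(3,4-dimethoxyphenyl)-3-hydroxypropyl 4-methylbenzenesulfonate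
Conditions: TsCl (1.1 equiv), pyridine, CH2Cl2, 0 °C
Reagents that add atoms: p-toluenesulfonyl chloride Cc1ccc(cc1)S(Cl)(=O)=O
Why: Selective sulfonylation of the unhindered primary hydroxyl over the hindered secondary benzylic hydroxyl at low temperature.

Step 7
Reactants: 13 the primary tosylate
Product: 14 (1S,2S)-2-(4-allyl-2,6-dimethoxyphenoxy)-1-(3,4-dimethoxyphenyl)propan-1-ol (threo)
Conditions: LiEt3BH (3 equiv), THF, 0 °C → rt; then H2O
Reagents that add atoms: none
Why: SN2 hydride displacement of a primary tosylate creates the C9 methyl group, while the C7 alkoxide is held as its triethylborate and so does not close an oxetane, and neither stereocenter takes part.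

Step 8
Reactants: 14 the threo alcohol
Product: 15 (1R,2S)-2-(4-allyl-2,6-dimethoxyphenoxy)-1-(3,4-dimethoxyphenyl)propyl 4-nitrobenzoate (erythro)
Conditions: 4-nitrobenzoic acid, PPh3, DIAD, THF, 0 °C → rt
Reagents that add atoms: 4-nitrobenzoic acid OC(=O)c1ccc(cc1)[N+](=O)[O-]
Why: Mitsunobu reaction in which the C7 alkoxyphosphonium ion is displaced by 4-nitrobenzoate with SN2 inversion (7S → 7R), converting threo into erythro while C8 stays S, the acidic 4-nitrobenzoic acid being the most dependable partner for a hindered secondary alcohol.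

Step 9
Reactants: 15 the erythro 4-nitrobenzoate
Product: 16 (1R,2S)-2-(4-allyl-2,6-dimethoxyphenoxy)-1-(3,4-dimethoxyphenyl)propan-1-ol (erythro)
Conditions: K2CO3 (0.3 equiv), MeOH/THF, rt
Reagents that add atoms: none
Why: Base-catalysed transesterification cleaves the activated aryl ester at the acyl carbon, so the C7–O bond and its R configuration are retained.

Step 10
Reactants: 16 the erythro alcohol
Product: 17 Maceneolignan H, (1R,2S)-2-(4-allyl-2,6-dimethoxyphenoxy)-1-(3,4-dimethoxyphenyl)propyl acetate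
Conditions: Ac2O, pyridine, 4-(dimethylamino)pyridine (0.1 equiv), CH2Cl2, 0 °C → rt
Reagents that add atoms: acetic anhydride CC(=O)OC(C)=O
Why: Nucleophile-catalysed O-acylation of the secondary alcohol takes place at oxygen, so both stereocenters are retained.

## Compound list

1 | 4-allyl-2,6-dimethoxyphenol (methoxyeugenol) | C=CCc1cc(OC)c(O)c(OC)c1 | starting material
2 | ethyl bromoacetate | CCOC(=O)CBr | starting material
3 | ethyl 2-(4-allyl-2,6-dimethoxyphenoxy)acetate | C=CCc1cc(OC)c(OCC(=O)OCC)c(OC)c1 | intermediate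
4 | 2-(4-allyl-2,6-dimethoxyphenoxy)acetic acid | C=CCc1cc(OC)c(OCC(=O)O)c(OC)c1 | intermediate
5 | (R)-4-benzyl-2-oxazolidinone | O=C1N[C@H](Cc2ccccc2)CO1 | starting material
6 | 2-(4-allyl-2,6-dimethoxyphenoxy)acetic pivalic anhydride (mixed pivalic anhydride) | C=CCc1cc(OC)c(OCC(=O)OC(=O)C(C)(C)C)c(OC)c1 | intermediate (not isolated)
7 | (R)-4-benzyl-3-[2-(4-allyl-2,6-dimethoxyphenoxy)acetyl]oxazolidin-2-one | C=CCc1cc(OC)c(OCC(=O)N2[C@H](Cc3ccccc3)COC2=O)c(OC)c1 | intermediate
8 | 3,4-dimethoxybenzaldehyde (veratraldehyde) | COc1ccc(C=O)cc1OC | starting material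
9 | dibutylboron Z-enolate of 7 (aryloxy cis to O–B) | C=CCc1cc(OC)c(O/C=C(\OB(CCCC)CCCC)N2[C@H](Cc3ccccc3)COC2=O)c(OC)c1 | intermediate (not isolated)
10 | dibutylboron aldolate of 11 (boron on the C7 oxygen) | C=CCc1cc(OC)c(O[C@@H](C(=O)N2[C@H](Cc3ccccc3)COC2=O)[C@@H](OB(CCCC)CCCC)c4ccc(OC)c(OC)c4)c(OC)c1 | intermediate (not isolated)
11 | (R)-4-benzyl-3-[(2R,3S)-2-(4-allyl-2,6-dimethoxyphenoxy)-3-(3,4-dimethoxyphenyl)-3-hydroxypropanoyl]oxazolidin-2-one | C=CCc1cc(OC)c(O[C@@H](C(=O)N2[C@H](Cc3ccccc3)COC2=O)[C@@H](O)c4ccc(OC)c(OC)c4)c(OC)c1 | intermediate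
12 | (1S,2S)-2-(4-allyl-2,6-dimethoxyphenoxy)-1-(3,4-dimethoxyphenyl)propane-1,3-diol (threo) | C=CCc1cc(OC)c(O[C@@H](CO)[C@@H](O)c2ccc(OC)c(OC)c2)c(OC)c1 | intermediate
13 | (2S,3S)-2-(4-allyl-2,6-dimethoxyphenoxy)-3-(3,4-dimethoxyphenyl)-3-hydroxypropyl 4-methylbenzenesulfonate | C=CCc1cc(OC)c(O[C@@H](COS(=O)(=O)c2ccc(C)cc2)[C@@H](O)c3ccc(OC)c(OC)c3)c(OC)c1 | intermediate
14 | (1S,2S)-2-(4-allyl-2,6-dimethoxyphenoxy)-1-(3,4-dimethoxyphenyl)propan-1-ol (threo, 7S,8S) | C=CCc1cc(OC)c(O[C@@H](C)[C@@H](O)c2ccc(OC)c(OC)c2)c(OC)c1 | intermediate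
15 | (1R,2S)-2-(4-allyl-2,6-dimethoxyphenoxy)-1-(3,4-dimethoxyphenyl)propyl 4-nitrobenzoate (erythro) | C=CCc1cc(OC)c(O[C@@H](C)[C@H](OC(=O)c2ccc(cc2)[N+](=O)[O-])c3ccc(OC)c(OC)c3)c(OC)c1 | intermediate
16 | (1R,2S)-2-(4-allyl-2,6-dimethoxyphenoxy)-1-(3,4-dimethoxyphenyl)propan-1-ol (erythro, 7R,8S) | C=CCc1cc(OC)c(O[C@@H](C)[C@H](O)c2ccc(OC)c(OC)c2)c(OC)c1 | intermediate
17 | Maceneolignan H, (1R,2S)-2-(4-allyl-2,6-dimethoxyphenoxy)-1-(3,4-dimethoxyphenyl)propyl acetate | C=CCc1cc(OC)c(O[C@@H](C)[C@H](OC(C)=O)c2ccc(OC)c(OC)c2)c(OC)c1 | target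

## Step count and risks

Total step count: 10. Longest linear sequence: 10 steps (1 → 17); 5 and 8 enter as purchased compounds.

The three steps most likely to fail:

**Step 4 (boron aldol).** The enolate carries a bulky, potentially chelating 2,6-dimethoxyaryloxy group and the aldehyde is electron-rich, so conversion or the syn selectivity could fall short. The fallback sets out from ester 3 and forms the same C7–C8 bond by a crossed Claisen condensation. Ester 3 is deprotonated with LiN(SiMe3)2 (2.2 equiv, THF, −78 °C) and acylated with 3,4-dimethoxybenzoyl chloride to give racemic, configurationally labile ethyl 2-(4-allyl-2,6-dimethoxyphenoxy)-3-(3,4-dimethoxyphenyl)-3-oxopropanoate F1. Asymmetric transfer hydrogenation under dynamic kinetic resolution (RuCl[(R,R)-TsDPEN](p-cymene), HCO2H/Et3N 5:2, CH2Cl2, 30 °C) leaves the allyl group alone and gives the syn hydroxy ester ethyl (2R,3S)-2-(4-allyl-2,6-dimethoxyphenoxy)-3-(3,4-dimethoxyphenyl)-3-hydroxypropanoate F2. The catalyst hand is chosen by the usual aryl-ketone mnemonic and the syn outcome by analogy with α-alkoxy β-keto esters, so both should be confirmed by comparison with 12. LiBH4 (THF, 0 °C) then reduces F2 to diol 12, where the route is rejoined at step 6.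

**Step 7 (hydride displacement next to a free alkoxide).** Oxetane formation or sluggish displacement beside the branched C8 could intervene. The fallback sets out from tosylate 13 and replaces the ionic reduction by a radical one. Finkelstein exchange (NaI, acetone, reflux) gives (1S,2R)-2-(4-allyl-2,6-dimethoxyphenoxy)-1-(3,4-dimethoxyphenyl)-3-iodopropan-1-ol F3. Radical deiodination (Bu3SnH, azobisisobutyronitrile, toluene, 80 °C, high Bu3SnH concentration so that hydrogen transfer outruns loss of aryloxyl) delivers threo alcohol 14, where the route is rejoined at step 8.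

**Step 8 (Mitsunobu at an electron-rich benzylic carbinol).** Ionisation of the alkoxyphosphonium ion could erode the inversion or cause elimination. The fallback sets out from threo alcohol 14 and resets C7 by substrate control. Oxidation with Dess–Martin periodinane (NaHCO3, CH2Cl2, 0 °C) gives (S)-2-(4-allyl-2,6-dimethoxyphenoxy)-1-(3,4-dimethoxyphenyl)propan-1-one F4, which is used at once to avoid epimerisation at C8. Chelation-controlled reduction with Zn(BH4)2 (Et2O, −30 °C) delivers hydride to the Cram chelate from the side of the C8 hydrogen and gives erythro alcohol 16 directly. The route is rejoined at step 10, with steps 8 and 9 skipped.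

## Further compounds

F1 | step 4 | ethyl 2-(4-allyl-2,6-dimethoxyphenoxy)-3-(3,4-dimethoxyphenyl)-3-oxopropanoate (racemic) | C=CCc1cc(OC)c(OC(C(=O)OCC)C(=O)c2ccc(OC)c(OC)c2)c(OC)c1
F2 | step 4 | ethyl (2R,3S)-2-(4-allyl-2,6-dimethoxyphenoxy)-3-(3,4-dimethoxyphenyl)-3-hydroxypropanoate | C=CCc1cc(OC)c(O[C@@H](C(=O)OCC)[C@@H](O)c2ccc(OC)c(OC)c2)c(OC)c1
F3 | step 7 | (1S,2R)-2-(4-allyl-2,6-dimethoxyphenoxy)-1-(3,4-dimethoxyphenyl)-3-iodopropan-1-ol | C=CCc1cc(OC)c(O[C@@H](CI)[C@@H](O)c2ccc(OC)c(OC)c2)c(OC)c1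
F4 | step 8 | (S)-2-(4-allyl-2,6-dimethoxyphenoxy)-1-(3,4-dimethoxyphenyl)propan-1-one | C=CCc1cc(OC)c(O[C@@H](C)C(=O)c2ccc(OC)c(OC)c2)c(OC)c1
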